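Monday's run stood at 19.0% of product after 1.00 min, and a second-order law, rate proportional to electrophile times nucleophile, gave me 2.27 /M/min from that reading, taken while the product formed was less than the free base charged.

common to all: electrophile 0.050 M
- Saturday's: nucleophile 0.044 M; free base 0.015 M; run made earlier
- Monday's: nucleophile 0.098 M; free base 0.015 M; run made earlier
- flask: nucleophile 0.0650 M; free base 0.0150 M; time 8.0 min

- Saturday's (time / min: product / %, electrophile / %): 0.500: 5.7, 95.0; 1.50: 12.2, 86.8; 3.00: 22.6, 78.7; 5.00: 31.7, 67.8; 6.00: 38.6, 65.5
- Monday's (time / min: product / %, electrophile / %): 0.500: 9.5, 90.8; 1.00: 19.0, 81.4; 2.00: 33.0, 65.7; 3.00: 42.4, 57.1; 6.00: 66.4, 38.1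

(standard deviation of a reading: 1 percentage point)



1. product at 8.0 min, in percent of the electrophile charged
2. concentration of acid set free in solution at 8.0 min, in percent of saturation

I compared two times for the new flask. The first I called the base time, the moment when product equals the free base charged, the acid scavenger, which is 30.0% of the electrophile charged; the law put it at 2.77 min. The second was the reading time, 8.0 min, which lay 2.89 base times out. So I expected acid to pass beyond the base. The law gave 57.5% of product, and I took that as high: the law counts no nucleophile lost to acid. By the law the excess acid came to 21.2% of the nucleophile charge, with 55.8% of that charge unreacted to receive it, so I expected the nucleophile to take the excess up.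

The forecast said 56% of product and 50% of saturation, and reasoned that “free acid seems harmless up to about 0.018 M”.

The flask gave 54.4% of product, with acid set free at 0.993% of saturation.

    acid set free + free base ⇌ salt of the base, settled at all times (K = 2.10 × 10⁵ /M)
    nucleophile + acid set free ⇌ protonated nucleophile, settled at all times (K = 2900 /M)
    electrophile + nucleophile → acid set free + product (k = 0.0390 /M/s)
    crystals ⇌ acid set free, rate k4*(cs4 - [acid set free]) while solid is left; crystals form when [acid set free] > cs4 (solubility = 17.0 mM, k = 0.200 /s)

At 8.00 min this flask held free base at 2.74% of its charge and protonated nucleophile at 19.1% of the nucleophile charge. The neighbour charged with 0.026 M of nucleophile had by the same law a base time of 9.26 min, longer than its reading time. At 8.00 min that neighbour held 27.8% of product, free base at 14.0% of its charge, and protonated nucleophile at 3.65% of the nucleophile charge.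

(The readings come from a simulation for an exercise; the scatter is artificial.)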